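The cyclohexane ring is cut at C1–C2 and C4–C5 (quinic acid numbering) into two three-carbon pieces. The route exploits the 1,3-relationship of the C1 and C5 carbinols to C3: with C3 as a ketone, C2 and C4 are both nucleophilic, while C1 (an α-keto ester carbon) and C5 are electrophilic. One amine-catalysed Michael/aldol annulation of a silyloxyacetone (C2–C3–C4) with a 4-silyl-2-oxobut-3-enoate (C5–C6–C1 plus carboxyl) closes the ring. The C5 hydroxyl travels as a C–SiMe2Ph group, which cannot be eliminated and is later oxidised with retention. Ketone reduction, lactonisation to the quinide and two ordered acylations complete the target.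

Key step: step 2

Remark on numbering: ring atoms are numbered as in quinic acid (C1 carries the carboxyl carbon, C3 the caffeoyl ester, C4 the p-coumaroyl ester, C5 the free hydroxyl).
Remark on the catalyst hand: the (1R,2R) amine–thiourea is assumed to deliver C5 as R (attack on the Si face of C5 of 4); the (1S,2S) catalyst would give the mirror-image series and would be used instead if the sense is the opposite.
Remark on materials: 3,4-diacetoxycinnamic acid and 4-acetoxycinnamic acid are taken as purchased.

Step 1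
Reactants: 1 ethynyl(dimethyl)phenylsilane; 2 ethyl chlorooxoacetate
Product: 4 ethyl (E)-4-[dimethyl(phenyl)silyl]-2-oxobut-3-enoate, via alkenylzirconocene chloride 3 (not isolated)
Conditions: Cp2Zr(H)Cl, CH2Cl2, rt; then 2, CuBr·SMe2 (10 mol %), 0 °C → rt
Reagents that add atoms: none
Why: syn-hydrozirconation should place zirconium on the unsubstituted alkyne carbon, and copper-catalysed acylation of the alkenylzirconocene with the acid chloride should keep the E geometry.

Step 2
Reactants: 4 ethyl (E)-4-[dimethyl(phenyl)silyl]-2-oxobut-3-enoate; 5 1-[(tert-butyldimethylsilyl)oxy]propan-2-one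
Product: 7 ethyl (1S,4R,5R)-4-[(tert-butyldimethylsilyl)oxy]-5-[dimethyl(phenyl)silyl]-1-hydroxy-3-oxocyclohexane-1-carboxylate, via Michael adduct 6 (not isolated)
Conditions: 1-[(1R,2R)-2-aminocyclohexyl]-3-[3,5-bis(trifluoromethyl)phenyl]thiourea (20 mol %), PhCO2H (20 mol %), 5 (3 equiv), toluene, 25 °C
Reagents that add atoms: none
Why: The primary amine condenses with 5 to the more substituted, oxygen-bearing enamine, whose C4 adds to C5 of enone 4 (C4–C5 bond); the 2,6-diketo ester 6 then forms the methyl-side enamine, whose C2 attacks the C1 keto-ester carbonyl (C1–C2 bond). This is the amine-catalysed formal [3+3] Michael/aldol annulation of enolisable ketones with β,γ-unsaturated α-keto esters, applied here to a β-silyl acceptor. The ring closes in the aldol event by a 6-(enolendo)-exo-trig attack through a chair in which SiMe2Ph, OTBS and CO2Et are all equatorial. C5 is set by the catalyst (enamine attack on the Si face of C5 while the thiourea holds the 1,2-dicarbonyl unit), C4 is epimerisable through the enamine and should settle trans to silicon, and C1 follows from the chair, which places the ester cis to silicon and the new hydroxyl axial. The step needs conjugate addition at C5 instead of 1,2-addition to the keto ester, and reaction of 5 through C4 first and C2 second; the soft enamine and the reversibility of the 1,2-aldol favour the former, and the preference of α-oxygenated ketones for the substituted enamine secures the latter. Silicon in place of oxygen at C5 removes both β-elimination and the enolisation that a free 2,4-dioxobutanoate would suffer.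

Step 3
Reactants: 7 ethyl (1S,4R,5R)-4-[(tert-butyldimethylsilyl)oxy]-5-[dimethyl(phenyl)silyl]-1-hydroxy-3-oxocyclohexane-1-carboxylate
Product: 8 ethyl (1S,3R,4R,5R)-4-[(tert-butyldimethylsilyl)oxy]-5-[dimethyl(phenyl)silyl]-1,3-dihydroxycyclohexane-1-carboxylate
Conditions: LiBH(s-Bu)3 (L-Selectride, 2.2 equiv), THF, −78 °C; then H2O
Reagents that add atoms: none
Why: diastereoselective ketone reduction, in which the bulky hydride should attack C3 from the equatorial direction, away from the axial C1 oxygen, to give the axial alcohol cis to O-4 and O-1.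

Step 4
Reactants: 8 ethyl (1S,3R,4R,5R)-4-[(tert-butyldimethylsilyl)oxy]-5-[dimethyl(phenyl)silyl]-1,3-dihydroxycyclohexane-1-carboxylate
Product: 9 ethyl 4-O-(tert-butyldimethylsilyl)quinate (1-OH, 3-OH and O-4 cis to one another; 5-OH trans to O-4 and cis to the ester)
Conditions: KBr, AcOOH, NaOAc, AcOH, 0 °C → rt
Reagents that add atoms: peracetic acid CC(=O)OO
Why: Fleming–Tamao oxidation, in which bromodesilylation of the phenyl group and peracid-induced 1,2-shift of C5 from silicon to oxygen proceed with retention, so the equatorial C–Si bond should become the equatorial C5–OH.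

Step 5
Reactants: 9 ethyl 4-O-(tert-butyldimethylsilyl)quinate
Product: 10 4-O-(tert-butyldimethylsilyl)quinide (1,5-lactone; O-5 bonded to the carboxyl carbon)
Conditions: camphorsulfonic acid (10 mol %), toluene, 80 °C, 5 Å molecular sieves
Reagents that add atoms: none
Why: acid-catalysed lactonisation (transesterification) of the C5 hydroxyl, which is cis to the ester, should give the bicyclic γ-lactone as quinic acid derivatives do, masking O-5 and the carboxyl group together.

Step 6
Reactants: 10 4-O-(tert-butyldimethylsilyl)quinide; 11 (E)-3,4-diacetoxycinnamic acid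
Product: 13 3-O-[(E)-3,4-diacetoxycinnamoyl]-4-O-(tert-butyldimethylsilyl)quinide, via diacetoxycinnamoyl chloride 12 (not isolated)
Conditions: 11, (COCl)2, DMF (cat.), CH2Cl2, 0 °C → rt, evaporate; then 10, pyridine, DMAP (cat.), CH2Cl2, 0 °C → rt
Reagents that add atoms: none
Why: DMAP-catalysed esterification of the only secondary hydroxyl (O-3); the tertiary bridgehead O-1 should be far less reactive toward the acid chloride.

Step 7
Reactants: 13 3-O-[(E)-3,4-diacetoxycinnamoyl]-4-O-(tert-butyldimethylsilyl)quinide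
Product: 14 3-O-[(E)-3,4-diacetoxycinnamoyl]quinide (free 4-OH and 1-OH)
Conditions: HF·pyridine, THF, pyridine, 0 °C → rt
Reagents that add atoms: none
Why: fluoride-mediated silyl ether cleavage under buffered acidic conditions, which should leave the lactone, aryl acetates and cinnamate intact and should not promote 3→4 acyl migration.

Step 8
Reactants: 14 3-O-[(E)-3,4-diacetoxycinnamoyl]quinide; 15 (E)-4-acetoxycinnamic acid
Product: 17 3-O-[(E)-3,4-diacetoxycinnamoyl]-4-O-[(E)-4-acetoxycinnamoyl]quinide, via acetoxycinnamoyl chloride 16 (not isolated)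
Conditions: 15, (COCl)2, DMF (cat.), CH2Cl2, 0 °C → rt, evaporate; then 14, pyridine, DMAP (cat.), CH2Cl2, −20 °C → rt
Reagents that add atoms: none
Why: DMAP-catalysed esterification of the remaining secondary (axial) hydroxyl O-4 with the preformed acid chloride at low temperature, intended to be faster than acyl migration.

Step 9
Reactants: 17 3-O-[(E)-3,4-diacetoxycinnamoyl]-4-O-[(E)-4-acetoxycinnamoyl]quinide
Product: 18 3-O-caffeoyl-4-O-p-coumaroylquinic acid, (1R,3R,4S,5R)-3-{[(E)-3-(3,4-dihydroxyphenyl)prop-2-enoyl]oxy}-1,5-dihydroxy-4-{[(E)-3-(4-hydroxyphenyl)prop-2-enoyl]oxy}cyclohexane-1-carboxylic acid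
Conditions: 1 M aq. HCl, THF, 25 → 40 °C
Reagents that add atoms: water O
Why: acid-catalysed hydrolysis should open the strained lactone and remove the three phenolic acetates, while the two alkyl cinnamates hydrolyse more slowly and acyl migration is suppressed at low pH.

Compound list
1 | ethynyl(dimethyl)phenylsilane | C#C[Si](C)(C)c1ccccc1 | starting material
2 | ethyl chlorooxoacetate | CCOC(=O)C(Cl)=O | starting material
3 | {(E)-2-[dimethyl(phenyl)silyl]ethenyl}zirconocene chloride, Cp2Zr(Cl)CH=CHSiMe2Ph | C[Si](C)(/C=C/[Zr](Cl)(C1C=CC=C1)C1C=CC=C1)c1ccccc1 | intermediate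
4 | ethyl (E)-4-[dimethyl(phenyl)silyl]-2-oxobut-3-enoate | CCOC(=O)C(=O)/C=C/[Si](C)(C)c1ccccc1 | intermediate
5 | 1-[(tert-butyldimethylsilyl)oxy]propan-2-one | CC(=O)CO[Si](C)(C)C(C)(C)C | starting material
6 | ethyl (4R,5R)-5-[(tert-butyldimethylsilyl)oxy]-4-[dimethyl(phenyl)silyl]-2,6-dioxoheptanoate | CC(=O)[C@@H](O[Si](C)(C)C(C)(C)C)[C@H]([Si](C)(C)c1ccccc1)CC(=O)C(=O)OCC | intermediate
7 | ethyl (1S,4R,5R)-4-[(tert-butyldimethylsilyl)oxy]-5-[dimethyl(phenyl)silyl]-1-hydroxy-3-oxocyclohexane-1-carboxylate | CC(C)(C)[Si](C)(C)O[C@H]1[C@H]([Si](C)(C)c2ccccc2)C[C@](O)(C(=O)OCC)CC1=O | intermediate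
8 | ethyl (1S,3R,4R,5R)-4-[(tert-butyldimethylsilyl)oxy]-5-[dimethyl(phenyl)silyl]-1,3-dihydroxycyclohexane-1-carboxylate | CC(C)(C)[Si](C)(C)O[C@H]1[C@H]([Si](C)(C)c2ccccc2)C[C@](O)(C(=O)OCC)C[C@H]1O | intermediate
9 | ethyl 4-O-(tert-butyldimethylsilyl)quinate | CC(C)(C)[Si](C)(C)O[C@H]1[C@H](O)C[C@](O)(C(=O)OCC)C[C@H]1O | intermediate
10 | 4-O-(tert-butyldimethylsilyl)quinide (1,5-lactone) | CC(C)(C)[Si](C)(C)O[C@H]1[C@H]2C[C@](O)(C(=O)O2)C[C@H]1O | intermediate
11 | (E)-3,4-diacetoxycinnamic acid | CC(=O)Oc1ccc(/C=C/C(=O)O)cc1OC(C)=O | starting material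
12 | (E)-3,4-diacetoxycinnamoyl chloride | CC(=O)Oc1ccc(/C=C/C(Cl)=O)cc1OC(C)=O | intermediate
13 | 3-O-[(E)-3,4-diacetoxycinnamoyl]-4-O-(tert-butyldimethylsilyl)quinide | CC(C)(C)[Si](C)(C)O[C@H]1[C@H]2C[C@](O)(C(=O)O2)C[C@H]1OC(=O)/C=C/c1ccc(OC(C)=O)c(OC(C)=O)c1 | intermediate
14 | 3-O-[(E)-3,4-diacetoxycinnamoyl]quinide | O[C@H]1[C@H]2C[C@](O)(C(=O)O2)C[C@H]1OC(=O)/C=C/c1ccc(OC(C)=O)c(OC(C)=O)c1 | intermediate
15 | (E)-4-acetoxycinnamic acid | CC(=O)Oc1ccc(/C=C/C(=O)O)cc1 | starting material
16 | (E)-4-acetoxycinnamoyl chloride | CC(=O)Oc1ccc(/C=C/C(Cl)=O)cc1 | intermediate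
17 | 3-O-[(E)-3,4-diacetoxycinnamoyl]-4-O-[(E)-4-acetoxycinnamoyl]quinide | CC(=O)Oc1ccc(/C=C/C(=O)O[C@H]2[C@H]3C[C@](O)(C(=O)O3)C[C@H]2OC(=O)/C=C/c2ccc(OC(C)=O)c(OC(C)=O)c2)cc1 | intermediate
18 | 3-O-caffeoyl-4-O-p-coumaroylquinic acid, (1R,3R,4S,5R) | O=C(/C=C/c1ccc(O)cc1)O[C@H]1[C@H](O)C[C@](O)(C(=O)O)C[C@H]1OC(=O)/C=C/c1ccc(O)c(O)c1 | target

Total step count: 9. Longest linear sequence: 9 steps (1 → 4 → 7 → 8 → 9 → 10 → 13 → 14 → 17 → 18).

Steps most likely to fail

Step 2. The enamine may add 1,2 to the keto-ester carbonyl instead of adding to the hindered silicon-bearing C5. Facial control at C5 may be insufficient, or the β-hydroxy ketone may dehydrate under the amine/acid conditions. The fallback makes the two bonds in two stages from the same components, setting out from 4 and 5. Soft enolisation of 5 (TMSOTf, NEt3) gives (Z)-1-[(tert-butyldimethylsilyl)oxy]-2-[(trimethylsilyl)oxy]prop-1-ene F1. Its inverse-electron-demand hetero-Diels–Alder reaction with 4 under [Cu((R,R)-t-Bu-box)](OTf)2, a bis(oxazoline) complex of divalent copper (ligand hand chosen for C5 as R), forms the C4–C5 bond and gives the all-cis dihydropyran F2. Mild aqueous acid (AcOH, H2O, THF) cleaves the silyl ketal and enol ether to the open diketone F3, the C4 epimer of 6. Pyrrolidinium acetate then equilibrates C4 through the enamine (there is no β-leaving group at C5) and closes the ring by the same aldol, coming back to the route at 7.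

Step 4. Acid may remove the C4 silyl ether, and the resulting β-hydroxysilane may undergo Peterson-type elimination across C4–C5; electrophilic bromine may also react elsewhere. The fallback sets out from 8 and oxidises the phenylsilane under basic conditions (KH, t-BuOOH, DMF; then TBAF, 60 °C), with no electrophile or acid. The phenyl group leaves as phenol and fluoride also strips the TBS ether, giving ethyl quinate F4. Lactonisation (TsOH cat., toluene, reflux) gives quinide F5. One equivalent of acid chloride 12 (pyridine, CH2Cl2, −20 °C) should acylate the equatorial 3-OH preferentially, as in the selective 3-O-silylation of quinide, coming back to the route at 14.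

Step 8. Base may promote migration of the caffeoyl ester from O-3 to the free O-4 before acylation, scrambling the two esters, and acylation of the hindered axial hydroxyl may be sluggish. The fallback sets out from 14 and builds the second cinnamate in place without a basic acylation. Heating with Meldrum's acid (toluene, 80 °C) gives the 4-O-malonate half-ester F6. Knoevenagel–Doebner condensation with 4-hydroxybenzaldehyde (pyridine, β-alanine cat., 40 °C) with loss of CO2 gives 3-O-[(E)-3,4-diacetoxycinnamoyl]-4-O-[(E)-4-hydroxycinnamoyl]quinide F7. F7 is hydrolysed under the conditions of step 9, coming back to the route at 18.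

Further compounds
F1 | step 2 | (Z)-1-[(tert-butyldimethylsilyl)oxy]-2-[(trimethylsilyl)oxy]prop-1-ene | C[Si](C)(C)O/C(C)=C\O[Si](C)(C)C(C)(C)C
F2 | step 2 | ethyl 3-[(tert-butyldimethylsilyl)oxy]-4-[dimethyl(phenyl)silyl]-2-methyl-2-[(trimethylsilyl)oxy]-3,4-dihydro-2H-pyran-6-carboxylate (2-OTMS, 3-OTBS and 4-silyl all cis) | C[C@@]1(O[Si](C)(C)C)[C@H](O[Si](C)(C)C(C)(C)C)[C@H]([Si](C)(C)c2ccccc2)C=C(C(=O)OCC)O1
F3 | step 2 | ethyl (4R,5S)-5-[(tert-butyldimethylsilyl)oxy]-4-[dimethyl(phenyl)silyl]-2,6-dioxoheptanoate | CC(=O)[C@H](O[Si](C)(C)C(C)(C)C)[C@H]([Si](C)(C)c1ccccc1)CC(=O)C(=O)OCC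
F4 | step 4 | ethyl quinate | O[C@H]1[C@H](O)C[C@](O)(C(=O)OCC)C[C@H]1O
F5 | step 4 | quinide (quinic acid 1,5-lactone) | O[C@H]1[C@H]2C[C@](O)(C(=O)O2)C[C@H]1O
F6 | step 8 | 3-O-[(E)-3,4-diacetoxycinnamoyl]-4-O-(carboxyacetyl)quinide | OC(=O)CC(=O)O[C@H]1[C@H]2C[C@](O)(C(=O)O2)C[C@H]1OC(=O)/C=C/c1ccc(OC(C)=O)c(OC(C)=O)c1
F7 | step 8 | 3-O-[(E)-3,4-diacetoxycinnamoyl]-4-O-[(E)-4-hydroxycinnamoyl]quinide | O=C(/C=C/c1ccc(O)cc1)O[C@H]1[C@H]2C[C@](O)(C(=O)O2)C[C@H]1OC(=O)/C=C/c1ccc(OC(C)=O)c(OC(C)=O)c1
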